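Plan
1. Retrosynthesis: C14–Br and the C11/C12 oxygens go back to a ring A dienone; the C7–C8 bond (ring B) is cut to a phenol carrying a 2-bromoethyl chain; the norbornane is cut at C2–C3 and C4–C5 (Diels–Alder) to a 2-aryl-3-alkylcyclopentenone, made by C9–C10 (Suzuki–Miyaura) and C5–C6 (Stork–Danheiser) unions.
2. Forward order: cyclopentenone → norbornane (rings C and D) → adjustment of C1, C4 and C7 → ring B by dearomatising C-alkylation with ring A present as an o-cresol → oxidation-level editing of ring A.
3. Enabling feature: ring A (C8, C9, C11–C14) is an o-cresol in disguise. C14 carries the phenolic oxygen, C8 (ortho) already carries the methyl group and C9 (meta) the norbornane, so the phenoxide can attack C7 through C8 in a six-membered array; C8 becomes the quaternary centre and the arene becomes a dienone with a handle on every other ring A carbon.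
4. Stereochemistry: C2, C4, C5 from a copper–bis(oxazoline)-catalysed endo Diels–Alder reaction; C10 by equilibration (aryl exo); C1 by exo hydride delivery; C8 from the chair that the norbornane imposes on ring B in the key step.
5. C9 by equilibration next to the C11 ketone (trans A/B fusion); C11 by equatorial methyl addition; C12 by axial conjugate borylation–oxidation; C14 by hydroxyl-directed hydrogenation of a bromoalkene.

Key step: step 16

Remarks
- Atom labels (arbitrary): C1 = CH–OMe; C2 = bridgehead CH next to it; C3 = CH2; C4 = CH–iPr; C5 = quaternary bridgehead; C6, C7 = the CH2–CH2 of ring B (C6 on C5); C8 = C(CH3) ring-fusion carbon; C9 = ring-fusion CH; C10 = norbornane CH bonded to C9; C11 = C(CH3)OH; C12 = CHOH; C13 = CH2; C14 = CHBr; C15 = bridging CH2. Ring A = C8, C9, C11–C14; ring B = C5–C10.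
- Norbornane locants in names: 1 = unsubstituted bridgehead (C2), 2 = oxygen-bearing carbon (C1), 3 = aryl-bearing carbon (C10), 4 = substituted bridgehead (C5), 5 = isopropyl-bearing carbon (C4). Absolute configuration is as in the SMILES.
- Assumption: (3-methoxy-2-methylphenyl)boronic acid, (1,3-dioxolan-2-ylmethyl)magnesium bromide, 3-acryloyloxazolidin-2-one and the (R,R)-tBu-box ligand are taken as catalogue items.

Step 1
Reactants: 1 3-ethoxycyclopent-2-en-1-one; 2 N-bromosuccinimide
Product: 3 2-bromo-3-ethoxycyclopent-2-en-1-one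
Conditions: NBS (1.05 equiv), CH2Cl2, 0 °C to rt
Reagents that add atoms: N-bromosuccinimide, O=C1CCC(=O)N1Br
Why: Electrophilic α-bromination of a vinylogous ester, whose α-carbon is the nucleophilic enol-ether carbon, should give the 2-bromo enone regiospecifically.

Step 2
Reactants: 3 2-bromo-3-ethoxycyclopent-2-en-1-one; 4 (3-methoxy-2-methylphenyl)boronic acid
Product: 5 3-ethoxy-2-(3-methoxy-2-methylphenyl)cyclopent-2-en-1-one
Conditions: Pd(OAc)2 (3 mol%), SPhos (6 mol%), K3PO4, toluene/H2O, 80 °C
Reagents that add atoms: (3-methoxy-2-methylphenyl)boronic acid, COc1cccc(B(O)O)c1C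
Why: Suzuki–Miyaura coupling of an α-bromo enone with a mono-ortho-substituted arylboronic acid is routine with a biarylphosphine ligand and forms the C9–C10 bond before C10 becomes a hindered sp3 centre.

Step 3
Reactants: 5 3-ethoxy-2-(3-methoxy-2-methylphenyl)cyclopent-2-en-1-one; 6 (1,3-dioxolan-2-ylmethyl)magnesium bromide; 7 water
Product: 9 3-(1,3-dioxolan-2-ylmethyl)-2-(3-methoxy-2-methylphenyl)cyclopent-2-en-1-one, via racemic bromomagnesium alkoxide adduct 8 (not isolated)
Conditions: 6 (2 equiv), THF, 0 °C to rt; then 1 M aq HCl, 0 °C, 20 min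
Reagents that add atoms: (1,3-dioxolan-2-ylmethyl)magnesium bromide, Br[Mg]CC1OCCO1; water, O
Why: Stork–Danheiser transposition (1,2-addition to the vinylogous ester, then acid hydrolysis and loss of water) installs C6–C7 on the enone β-carbon, and brief cold dilute acid should leave the dioxolane intact.

Step 4
Reactants: 9 3-(1,3-dioxolan-2-ylmethyl)-2-(3-methoxy-2-methylphenyl)cyclopent-2-en-1-one; 10 triisopropylsilyl trifluoromethanesulfonate
Product: 12 2-(triisopropylsilyloxy)-3-(3-methoxy-2-methylphenyl)-4-(1,3-dioxolan-2-ylmethyl)cyclopenta-1,3-diene, via lithium cross-conjugated dienolate 11 (not isolated)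
Conditions: LiN(iPr)2 (1.1 equiv), THF, −78 °C; then TIPSOTf, −78 to 0 °C; used at once
Reagents that add atoms: triisopropylsilyl trifluoromethanesulfonate, CC(C)[Si](OS(=O)(=O)C(F)(F)F)(C(C)C)C(C)C
Why: Kinetic α′-deprotonation of a 3-substituted cyclopentenone gives the cross-conjugated dienolate, and O-silylation turns it into a 2-silyloxycyclopentadiene that masks the C1 ketone until step 9.

Step 5
Reactants: 12 2-(triisopropylsilyloxy)-3-(3-methoxy-2-methylphenyl)-4-(1,3-dioxolan-2-ylmethyl)cyclopenta-1,3-diene; 13 3-acryloyloxazolidin-2-one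
Product: 14 3-{[2-(triisopropylsilyloxy)-3-(3-methoxy-2-methylphenyl)-4-(1,3-dioxolan-2-ylmethyl)bicyclo[2.2.1]hept-2-en-5-endo-yl]carbonyl}oxazolidin-2-one
Conditions: [Cu((R,R)-tBu-box)](SbF6)2 (10 mol%), CH2Cl2, −78 to −20 °C
Reagents that add atoms: 3-acryloyloxazolidin-2-one, C=CC(=O)N1CCOC1=O
Why: Diels–Alder reaction of the silyloxydiene with the chelated acrylimide: the unsubstituted enol-ether terminus bonds to the acrylate β-carbon, so the acyl-bearing carbon C4 ends next to the quaternary bridgehead C5, the acyl group sits endo, and the (R,R) ligand blocks the Re face of the α-carbon, which fixes C2, C4 and C5 in the absolute sense of the target.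

Step 6
Reactants: 14 Diels–Alder imide; 15 methanol; 16 methylmagnesium bromide
Product: 17 methyl 2-(triisopropylsilyloxy)-3-(3-methoxy-2-methylphenyl)-4-(1,3-dioxolan-2-ylmethyl)bicyclo[2.2.1]hept-2-ene-5-endo-carboxylate
Conditions: MeMgBr (1.2 equiv) added to MeOH/CH2Cl2 at 0 °C (forms MeOMgBr); then 14, 0 °C
Reagents that add atoms: methanol, CO
Why: Magnesium-methoxide transesterification of an N-acyloxazolidinone cleaves the exocyclic acyl group under conditions too mild to epimerise the endo α-stereocentre or to cleave the silyl enol ether.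

Step 7
Reactants: 17 methyl ester; 16 methylmagnesium bromide
Product: 19 2-[2-(triisopropylsilyloxy)-3-(3-methoxy-2-methylphenyl)-4-(1,3-dioxolan-2-ylmethyl)bicyclo[2.2.1]hept-2-en-5-endo-yl]propan-2-ol, via methyl ketone 18 (not isolated)
Conditions: MeMgBr (4 equiv), THF, 0 °C to rt
Reagents that add atoms: methylmagnesium bromide, C[Mg]Br
Why: Double Grignard addition to the ester gives the dimethylcarbinol that carries all three carbons of the isopropyl group, while the C1 ketone stays protected as its silyl enol ether.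

Step 8
Reactants: 19 tertiary alcohol
Product: 20 triisopropyl{[3-(3-methoxy-2-methylphenyl)-4-(1,3-dioxolan-2-ylmethyl)-5-endo-(prop-1-en-2-yl)bicyclo[2.2.1]hept-2-en-2-yl]oxy}silane
Conditions: Burgess reagent (methyl N-(triethylammoniosulfonyl)carbamate, 2 equiv), toluene, 60 °C
Reagents that add atoms: none
Why: Burgess dehydration is a neutral syn-elimination that avoids a carbocation beside the norbornane and should give mainly the isopropenyl group by loss of a methyl hydrogen.

Step 9
Reactants: 20 isopropenyl silyl enol ether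
Product: 21 3-exo-(3-methoxy-2-methylphenyl)-4-(1,3-dioxolan-2-ylmethyl)-5-endo-(prop-1-en-2-yl)bicyclo[2.2.1]heptan-2-one
Conditions: TBAF (1.2 equiv), THF, 0 °C to rt; aq NH4Cl
Reagents that add atoms: none
Why: Fluoride desilylation frees the C1 ketone, and under these basic conditions C10 equilibrates through the enolate to the exo-aryl isomer, because an endo aryl group would collide with the endo substituent on C4.

Step 10
Reactants: 21 isopropenyl ketone
Product: 22 3-exo-(3-methoxy-2-methylphenyl)-4-(1,3-dioxolan-2-ylmethyl)-5-endo-isopropylbicyclo[2.2.1]heptan-2-one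
Conditions: H2 (1 atm), Pd/C, EtOAc, rt
Reagents that add atoms: none
Why: Heterogeneous hydrogenation saturates the 1,1-disubstituted alkene without touching C4, and any isopropylidene isomer from step 8 should be reduced from the exo face to the same endo-isopropyl compound.

Step 11
Reactants: 22 isopropyl ketone
Product: 23 3-exo-(3-methoxy-2-methylphenyl)-4-(1,3-dioxolan-2-ylmethyl)-5-endo-isopropylbicyclo[2.2.1]heptan-2-endo-ol
Conditions: NaBH4, MeOH, −20 to 0 °C
Reagents that add atoms: none
Why: Borohydride reduction of a norbornan-2-one takes place from the exo face, which sets C1 with the hydroxyl endo and trans to the exo aryl group.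

Step 12
Reactants: 23 endo alcohol; 24 iodomethane
Product: 26 2-[2-endo-methoxy-3-exo-(3-methoxy-2-methylphenyl)-5-endo-isopropylbicyclo[2.2.1]heptan-4-ylmethyl]-1,3-dioxolane, via sodium alkoxide 25 (not isolated)
Conditions: NaH (1.5 equiv), THF/DMF, 0 °C; then MeI, rt
Reagents that add atoms: iodomethane, CI
Why: Williamson etherification installs the C1 methyl ether while no other free hydroxyl is present.

Step 13
Reactants: 26 methyl ether acetal; 7 water
Product: 28 2-[2-endo-methoxy-3-exo-(3-methoxy-2-methylphenyl)-5-endo-isopropylbicyclo[2.2.1]heptan-4-yl]ethan-1-ol, via aldehyde 27 (not isolated)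
Conditions: 1 M aq HCl, THF, rt; neutralise with NaHCO3; then NaBH4, MeOH, 0 °C
Reagents that add atoms: water, O
Why: Acetal hydrolysis followed at once by borohydride reduction gives the C7 alcohol without handling an aldehyde tethered to an electron-rich arene.

Step 14
Reactants: 28 aryl methyl ether alcohol
Product: 29 3-[4-(2-hydroxyethyl)-5-endo-isopropyl-2-endo-methoxybicyclo[2.2.1]heptan-3-exo-yl]-2-methylphenol
Conditions: NaSEt (6 equiv), DMF, 120 °C; aqueous work-up
Reagents that add atoms: none
Why: Thiolate SN2 demethylation cleaves only the aryl methyl ether, because phenoxide is a leaving group and the secondary alkoxide of the C1 ether is not.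

Step 15
Reactants: 29 phenol alcohol; 30 tetrabromomethane
Product: 31 3-[4-(2-bromoethyl)-5-endo-isopropyl-2-endo-methoxybicyclo[2.2.1]heptan-3-exo-yl]-2-methylphenol
Conditions: CBr4 (1.3 equiv), PPh3 (1.4 equiv), CH2Cl2, 0 °C
Reagents that add atoms: tetrabromomethane, BrC(Br)(Br)Br
Why: The Appel reaction converts the primary alcohol into the bromide and leaves the phenol untouched, since an aryloxyphosphonium ion cannot be displaced.

Step 16
Reactants: 31 bromoethyl phenol
Product: 33 tetracyclic dienone (ring B closed; C14=O; C12=C13; C9=C11; C8 quaternary with its methyl cis to C10–H), via potassium phenoxide 32 (not isolated)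
Conditions: t-BuOK (1.05 equiv), t-BuOH/THF, 0.01 M, 0 to 60 °C
Reagents that add atoms: none
Why: The potassium phenoxide 32 is an ambident nucleophile whose ortho carbon C8 (the methyl-bearing carbon next to the phenoxide carbon C14) displaces bromide from C7 in an intramolecular SN2 reaction, and because C8 already carries a methyl group the resulting cyclohexa-2,4-dienone cannot re-aromatise. The closest known reaction type is the intramolecular alkylative dearomatisation of phenols by tethered alkyl halides or sulfonates (ortho C-alkylation). Ring B is the only ring closed and it closes in the 6-exo-tet mode (C7 is the electrophilic atom and the C7–Br bond lies outside the new ring). The one new stereocentre C8 is set by the norbornane: the exo C10–C9 bond and the bridgehead C5–C6 bond fix the sign of the C9–C10–C5–C6 torsion, so ring B can reach a chair only when C7 approaches the arene face that leaves the C8 methyl axial and the dienone ring equatorial, whereas attack on the other face needs a twist-boat that drives C8 and its methyl into the C15 bridge. The step needs selectivity for C8 over the para carbon C11 and over oxygen: O-alkylation would require an eight-membered ring, and attack at C11 through the same chair would force the C8 methyl into the arene plane against C1–H (allylic 1,3-strain), where the ortho mode places only the small C11–H. One equivalent of base in t-BuOH keeps the phenoxide hydrogen-bonded, which favours C-alkylation, and leaves no strong base to eliminate HBr from the side chain.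

Step 17
Reactants: 33 tetracyclic dienone; 34 3-chloroperoxybenzoic acid
Product: 35 9,11-epoxide of 33 (oxygen on the ring A face that carries the C8 methyl)
Conditions: mCPBA (1.2 equiv), NaHCO3, CH2Cl2, 0 °C to rt
Reagents that add atoms: 3-chloroperoxybenzoic acid, OOC(=O)c1cccc(Cl)c1
Why: Prilezhaev epoxidation of a 2,4-dienone occurs at the more electron-rich γ,δ-alkene (C9=C11), expected from the face remote from the ring B carbons, and both new centres are cleared again in step 18.

Step 18
Reactants: 35 epoxy enone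
Product: 36 tetracyclic ene-dione (C11 and C14 ketones; C12=C13; C9–H trans to the C8 methyl)
Conditions: BF3·OEt2 (0.2 equiv), CH2Cl2, −78 to −20 °C; then Et3N (0.5 equiv), rt
Reagents that add atoms: none
Why: Meinwald rearrangement: Lewis-acid opening of the epoxide at the tertiary carbon C9 with a 1,2-hydride shift from C11 gives the C11 ketone (the electron-poor alkenyl carbon C12 is a poor migrating group), and C9, now α to a ketone, equilibrates to the trans ring fusion because the cis isomer would put C11 axial on ring B against the C15 bridge.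

Step 19
Reactants: 36 ene-dione; 37 methyllithium
Product: 38 tetracyclic hydroxy enone (C11 methyl trans and C11 hydroxyl cis to the C8 methyl; C12=C13; C14=O)
Conditions: CeCl3 (1.5 equiv), MeLi (1.4 equiv), THF, −78 °C; then 36, −78 °C
Reagents that add atoms: methyllithium, [Li]C
Why: Organocerium 1,2-addition is non-basic and should select the C11 carbonyl over the neopentyl C14 carbonyl, with attack from the face opposite the axial C8 methyl (equatorial attack), so the new methyl is equatorial and the hydroxyl axial as in the target.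

Step 20
Reactants: 38 hydroxy enone; 39 bis(pinacolato)diboron; 40 hydrogen peroxide
Product: 42 tetracyclic dihydroxy ketone (C11–OH and C12–OH trans-diaxial; C13 methylene; C14=O), via pinacol boronate 41 (not isolated)
Conditions: CuCl (5 mol%), DPEphos (5 mol%), NaOtBu (10 mol%), B2pin2 (1.2 equiv), MeOH (2 equiv), THF, rt; then 30% H2O2, pH 7 buffer, 0 °C
Reagents that add atoms: hydrogen peroxide, OO (bis(pinacolato)diboron, CC1(C)OB(B2OC(C)(C)C(C)(C)O2)OC1(C)C, supplies the boron of 41 only)
Why: Copper-catalysed conjugate borylation delivers boron axially to C12 on the face of C9–H, anti to the axial C11 hydroxyl and away from the axial C8 methyl, and the oxidation proceeds with retention to give the C12 alcohol trans to the C11 alcohol.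

Step 21
Reactants: 42 dihydroxy ketone; 43 2,4,6-triisopropylbenzenesulfonohydrazide
Product: 44 (E)-2,4,6-triisopropylbenzenesulfonylhydrazone of 42 at C14
Conditions: 43 (1.3 equiv), THF, cat. HCl, rt
Reagents that add atoms: 2,4,6-triisopropylbenzenesulfonohydrazide, CC(C)c1cc(C(C)C)c(S(=O)(=O)NN)c(C(C)C)c1
Why: Arylsulfonylhydrazone condensation proceeds under mild acid even for hindered ketones and places the sulfonamide syn to the C13 methylene, as the next step requires.

Step 22
Reactants: 44 sulfonylhydrazone; 45 1,2-dibromoethane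
Product: 47 tetracyclic bromoalkene diol (C13=C14 with bromine on C14; C11–OH and C12–OH as in 42), via trilithiated vinyllithium 46 (not isolated)
Conditions: n-BuLi (4.4 equiv), TMEDA, THF, −78 to 0 °C; then BrCH2CH2Br, −78 °C
Reagents that add atoms: 1,2-dibromoethane, BrCCBr
Why: Shapiro reaction: after deprotonation of the two hydroxyls and N–H, the only α-hydrogens (C13) are removed, loss of sulfinate and dinitrogen gives the C14 vinyllithium, and bromine transfer from 1,2-dibromoethane gives the bromoalkene without ever creating a cation next to the quaternary C8.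

Step 23
Reactants: 47 bromoalkene diol
Product: 48 CNP0130529.1 (target)
Conditions: H2 (1 atm), [Ir(cod)(PCy3)(py)]PF6 (10 mol%), CH2Cl2, rt
Reagents that add atoms: none
Why: Hydroxyl-directed homogeneous hydrogenation: the cationic iridium catalyst binds the pseudoaxial allylic C12 hydroxyl and adds H2 to the same face of C13=C14, which is also the face opposite the axial C8 methyl, so C14–H ends cis to C12–OH and bromine ends equatorial and cis to the C8 methyl.

Compound list
1 | 3-ethoxycyclopent-2-en-1-one | CCOC1=CC(=O)CC1 | starting material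
2 | N-bromosuccinimide | O=C1CCC(=O)N1Br | starting material
3 | 2-bromo-3-ethoxycyclopent-2-en-1-one | CCOC1=C(Br)C(=O)CC1 | intermediate
4 | (3-methoxy-2-methylphenyl)boronic acid | COc1cccc(B(O)O)c1C | starting material
5 | 3-ethoxy-2-(3-methoxy-2-methylphenyl)cyclopent-2-en-1-one | CCOC1=C(c2cccc(OC)c2C)C(=O)CC1 | intermediate
6 | (1,3-dioxolan-2-ylmethyl)magnesium bromide | Br[Mg]CC1OCCO1 | starting material
7 | water | O | starting material
8 | racemic bromomagnesium 1-(1,3-dioxolan-2-ylmethyl)-3-ethoxy-2-(3-methoxy-2-methylphenyl)cyclopent-2-en-1-olate | CCOC1=C(c2cccc(OC)c2C)C(O[Mg]Br)(CC2OCCO2)CC1 | intermediate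
9 | 3-(1,3-dioxolan-2-ylmethyl)-2-(3-methoxy-2-methylphenyl)cyclopent-2-en-1-one | O=C1CCC(CC2OCCO2)=C1c1cccc(OC)c1C | intermediate
10 | triisopropylsilyl trifluoromethanesulfonate | CC(C)[Si](OS(=O)(=O)C(F)(F)F)(C(C)C)C(C)C | starting material
11 | lithium 4-(1,3-dioxolan-2-ylmethyl)-3-(3-methoxy-2-methylphenyl)cyclopenta-1,3-dien-2-olate | [Li]OC1=CCC(CC2OCCO2)=C1c1cccc(OC)c1C | intermediate
12 | 2-(triisopropylsilyloxy)-3-(3-methoxy-2-methylphenyl)-4-(1,3-dioxolan-2-ylmethyl)cyclopenta-1,3-diene | CC(C)[Si](OC1=CCC(CC2OCCO2)=C1c1cccc(OC)c1C)(C(C)C)C(C)C | intermediate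
13 | 3-acryloyloxazolidin-2-one | C=CC(=O)N1CCOC1=O | starting material
14 | 3-{[2-(triisopropylsilyloxy)-3-(3-methoxy-2-methylphenyl)-4-(1,3-dioxolan-2-ylmethyl)bicyclo[2.2.1]hept-2-en-5-endo-yl]carbonyl}oxazolidin-2-one | COc1cccc(C2=C(O[Si](C(C)C)(C(C)C)C(C)C)[C@H]3C[C@@H](C(=O)N4CCOC4=O)[C@]2(CC4OCCO4)C3)c1C | intermediate
15 | methanol | CO | starting material
16 | methylmagnesium bromide | C[Mg]Br | starting material
17 | methyl 2-(triisopropylsilyloxy)-3-(3-methoxy-2-methylphenyl)-4-(1,3-dioxolan-2-ylmethyl)bicyclo[2.2.1]hept-2-ene-5-endo-carboxylate | COc1cccc(C2=C(O[Si](C(C)C)(C(C)C)C(C)C)[C@H]3C[C@@H](C(=O)OC)[C@]2(CC4OCCO4)C3)c1C | intermediate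
18 | 5-endo-acetyl analogue of 17 (methyl ketone) | COc1cccc(C2=C(O[Si](C(C)C)(C(C)C)C(C)C)[C@H]3C[C@@H](C(C)=O)[C@]2(CC4OCCO4)C3)c1C | intermediate
19 | 2-[2-(triisopropylsilyloxy)-3-(3-methoxy-2-methylphenyl)-4-(1,3-dioxolan-2-ylmethyl)bicyclo[2.2.1]hept-2-en-5-endo-yl]propan-2-ol | COc1cccc(C2=C(O[Si](C(C)C)(C(C)C)C(C)C)[C@H]3C[C@@H](C(C)(C)O)[C@]2(CC4OCCO4)C3)c1C | intermediate
20 | triisopropyl{[3-(3-methoxy-2-methylphenyl)-4-(1,3-dioxolan-2-ylmethyl)-5-endo-(prop-1-en-2-yl)bicyclo[2.2.1]hept-2-en-2-yl]oxy}silane | COc1cccc(C2=C(O[Si](C(C)C)(C(C)C)C(C)C)[C@H]3C[C@@H](C(C)=C)[C@]2(CC4OCCO4)C3)c1C | intermediate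
21 | 3-exo-(3-methoxy-2-methylphenyl)-4-(1,3-dioxolan-2-ylmethyl)-5-endo-(prop-1-en-2-yl)bicyclo[2.2.1]heptan-2-one | COc1cccc([C@@H]2C(=O)[C@H]3C[C@@H](C(C)=C)[C@]2(CC4OCCO4)C3)c1C | intermediate
22 | 3-exo-(3-methoxy-2-methylphenyl)-4-(1,3-dioxolan-2-ylmethyl)-5-endo-isopropylbicyclo[2.2.1]heptan-2-one | COc1cccc([C@@H]2C(=O)[C@H]3C[C@@H](C(C)C)[C@]2(CC4OCCO4)C3)c1C | intermediate
23 | 3-exo-(3-methoxy-2-methylphenyl)-4-(1,3-dioxolan-2-ylmethyl)-5-endo-isopropylbicyclo[2.2.1]heptan-2-endo-ol | COc1cccc([C@@H]2[C@@H](O)[C@H]3C[C@@H](C(C)C)[C@]2(CC4OCCO4)C3)c1C | intermediate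
24 | iodomethane | CI | starting material
25 | sodium alkoxide of 23 | COc1cccc([C@@H]2[C@@H](O[Na])[C@H]3C[C@@H](C(C)C)[C@]2(CC4OCCO4)C3)c1C | intermediate
26 | 2-[2-endo-methoxy-3-exo-(3-methoxy-2-methylphenyl)-5-endo-isopropylbicyclo[2.2.1]heptan-4-ylmethyl]-1,3-dioxolane | COc1cccc([C@@H]2[C@@H](OC)[C@H]3C[C@@H](C(C)C)[C@]2(CC4OCCO4)C3)c1C | intermediate
27 | [2-endo-methoxy-3-exo-(3-methoxy-2-methylphenyl)-5-endo-isopropylbicyclo[2.2.1]heptan-4-yl]acetaldehyde | COc1cccc([C@@H]2[C@@H](OC)[C@H]3C[C@@H](C(C)C)[C@]2(CC=O)C3)c1C | intermediate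
28 | 2-[2-endo-methoxy-3-exo-(3-methoxy-2-methylphenyl)-5-endo-isopropylbicyclo[2.2.1]heptan-4-yl]ethan-1-ol | COc1cccc([C@@H]2[C@@H](OC)[C@H]3C[C@@H](C(C)C)[C@]2(CCO)C3)c1C | intermediate
29 | 3-[4-(2-hydroxyethyl)-5-endo-isopropyl-2-endo-methoxybicyclo[2.2.1]heptan-3-exo-yl]-2-methylphenol | Oc1cccc([C@@H]2[C@@H](OC)[C@H]3C[C@@H](C(C)C)[C@]2(CCO)C3)c1C | intermediate
30 | tetrabromomethane | BrC(Br)(Br)Br | starting material
31 | 3-[4-(2-bromoethyl)-5-endo-isopropyl-2-endo-methoxybicyclo[2.2.1]heptan-3-exo-yl]-2-methylphenol | Oc1cccc([C@@H]2[C@@H](OC)[C@H]3C[C@@H](C(C)C)[C@]2(CCBr)C3)c1C | intermediate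
32 | potassium phenoxide of 31 | [K]Oc1cccc([C@@H]2[C@@H](OC)[C@H]3C[C@@H](C(C)C)[C@]2(CCBr)C3)c1C | intermediate
33 | tetracyclic dienone (C14=O; C12=C13; C9=C11; C8 quaternary) | CO[C@H]1[C@H]2C[C@@H](C(C)C)[C@]3(CC[C@@]4(C)C([C@H]13)=CC=CC4=O)C2 | intermediate
34 | 3-chloroperoxybenzoic acid | OOC(=O)c1cccc(Cl)c1 | starting material
35 | 9,11-epoxide of 33 | CO[C@H]1[C@H]2C[C@@H](C(C)C)[C@]3(CC[C@@]4(C)[C@]5([C@H]13)O[C@@H]5C=CC4=O)C2 | intermediate
36 | tetracyclic ene-dione (C11=O; C14=O; C12=C13; trans A/B) | CO[C@H]1[C@H]2C[C@@H](C(C)C)[C@]3(CC[C@@]4(C)[C@H]([C@H]13)C(=O)C=CC4=O)C2 | intermediate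
37 | methyllithium | [Li]C | starting material
38 | tetracyclic hydroxy enone (C11 methyl carbinol; C12=C13; C14=O) | CO[C@H]1[C@H]2C[C@@H](C(C)C)[C@]3(CC[C@@]4(C)[C@H]([C@H]13)[C@](C)(O)C=CC4=O)C2 | intermediate
39 | bis(pinacolato)diboron | CC1(C)OB(B2OC(C)(C)C(C)(C)O2)OC1(C)C | starting material
40 | hydrogen peroxide | OO | starting material
41 | C12 pinacol boronate of the C14 ketone | CO[C@H]1[C@H]2C[C@@H](C(C)C)[C@]3(CC[C@@]4(C)[C@H]([C@H]13)[C@](C)(O)[C@@H](B5OC(C)(C)C(C)(C)O5)CC4=O)C2 | intermediate
42 | tetracyclic dihydroxy ketone (C11–OH; C12–OH; C14=O) | CO[C@H]1[C@H]2C[C@@H](C(C)C)[C@]3(CC[C@@]4(C)[C@H]([C@H]13)[C@](C)(O)[C@@H](O)CC4=O)C2 | intermediate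
43 | 2,4,6-triisopropylbenzenesulfonohydrazide | CC(C)c1cc(C(C)C)c(S(=O)(=O)NN)c(C(C)C)c1 | starting material
44 | (E)-2,4,6-triisopropylbenzenesulfonylhydrazone of 42 | CO[C@H]1[C@H]2C[C@@H](C(C)C)[C@]3(CC[C@@]4(C)[C@H]([C@H]13)[C@](C)(O)[C@@H](O)C/C4=N\NS(=O)(=O)c5c(C(C)C)cc(C(C)C)cc5C(C)C)C2 | intermediate
45 | 1,2-dibromoethane | BrCCBr | starting material
46 | C14 vinyllithium bis(lithium alkoxide) | CO[C@H]1[C@H]2C[C@@H](C(C)C)[C@]3(CC[C@@]4(C)[C@H]([C@H]13)[C@](C)(O[Li])[C@@H](O[Li])C=C4[Li])C2 | intermediate
47 | tetracyclic bromoalkene diol (C13=C14–Br) | CO[C@H]1[C@H]2C[C@@H](C(C)C)[C@]3(CC[C@@]4(C)[C@H]([C@H]13)[C@](C)(O)[C@@H](O)C=C4Br)C2 | intermediate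
48 | CNP0130529.1 | CO[C@H]1[C@H]2C[C@@H](C(C)C)[C@]3(CC[C@@]4(C)[C@H]([C@H]13)[C@](C)(O)[C@@H](O)C[C@@H]4Br)C2 | target

Total step count: 23. Longest linear sequence: 23 steps (from 1; all other inputs are purchased reagents).

Steps most likely to fail

Step 16 (key step). What may go wrong: C-alkylation at the unsubstituted para carbon C11 followed by re-aromatisation, closure through the twist-boat to the C8 epimer, or elimination of HBr from the side chain. Fallback, setting out from 29 and returning at 33, replaces the phenoxide by an enone dienolate. Hydrogenation of the phenol ring of 29 (H2, Pd/C, catalytic AlCl3, CH2Cl2) should give the keto alcohol F1 as a mixture of ring A epimers. Appel bromination (CBr4, PPh3) then gives the keto bromide F2. Dehydrogenation with IBX in DMSO through the more substituted enol gives the 2-methyl-3-substituted cyclohex-2-enone F3. With t-BuOK in t-BuOH the extended dienolate (deprotonation at C11) is alkylated at its α-carbon C8 by C7 through the same chair, with C9 still trigonal and C11–H in the plane, to give the β,γ-unsaturated ketone F4. A second IBX dehydrogenation across C12–C13 rejoins the route at dienone 33.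

Step 18. What may go wrong: migration of the alkenyl carbon C12 (ring contraction to an aldehyde) or skeletal shifts of the developing C9 cation in place of the hydride shift. Fallback, setting out from 33 and returning at 36, avoids cationic intermediates. Dissolving-metal 1,6-reduction (Li, liquid NH3, t-BuOH, THF, −78 °C, then NH4Cl) with kinetic α-protonation should give the β,γ-unsaturated ketone F5 (C11=C12; C9–H trans to the C8 methyl). Epoxidation with mCPBA from the face opposite the axial C8 methyl gives the β,γ-epoxy ketone F6. Et3N opens it by β-elimination to the γ-hydroxy enone F7, and MnO2 oxidation of the allylic alcohol gives ene-dione 36.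

Step 23. What may go wrong: hydrogenolysis of the C–Br bond on the metal, or delivery of hydrogen from the face of the tertiary C11 hydroxyl. Fallback, setting out from 47 and returning at 48, is a radical hydrogenation by hydrogen-atom transfer (Mn(dpm)3 catalyst, PhSiH3, t-BuOOH, i-PrOH, rt). This mode does not insert into carbon–halogen bonds, and the C14 radical should take up hydrogen on the axial side to leave bromine equatorial. No new compound is formed.

Further compounds
F1 | step 16 | 2-methyl-3-[4-(2-hydroxyethyl)-5-endo-isopropyl-2-endo-methoxybicyclo[2.2.1]heptan-3-exo-yl]cyclohexan-1-one (mixture of ring A epimers) | O=C1CCCC([C@@H]2[C@@H](OC)[C@H]3C[C@@H](C(C)C)[C@]2(CCO)C3)C1C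
F2 | step 16 | 2-methyl-3-[4-(2-bromoethyl)-5-endo-isopropyl-2-endo-methoxybicyclo[2.2.1]heptan-3-exo-yl]cyclohexan-1-one (mixture of ring A epimers) | O=C1CCCC([C@@H]2[C@@H](OC)[C@H]3C[C@@H](C(C)C)[C@]2(CCBr)C3)C1C
F3 | step 16 | 2-methyl-3-[4-(2-bromoethyl)-5-endo-isopropyl-2-endo-methoxybicyclo[2.2.1]heptan-3-exo-yl]cyclohex-2-en-1-one | O=C1CCCC([C@@H]2[C@@H](OC)[C@H]3C[C@@H](C(C)C)[C@]2(CCBr)C3)=C1C
F4 | step 16 | tetracyclic β,γ-unsaturated ketone (C14=O; C9=C11; C8 quaternary) | CO[C@H]1[C@H]2C[C@@H](C(C)C)[C@]3(CC[C@@]4(C)C([C@H]13)=CCCC4=O)C2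
F5 | step 18 | tetracyclic β,γ-unsaturated ketone (C14=O; C11=C12; trans A/B) | CO[C@H]1[C@H]2C[C@@H](C(C)C)[C@]3(CC[C@@]4(C)[C@H]([C@H]13)C=CCC4=O)C2
F6 | step 18 | 11,12-epoxide of F5 (oxygen on the face of C9–H) | CO[C@H]1[C@H]2C[C@@H](C(C)C)[C@]3(CC[C@@]4(C)[C@H]([C@H]13)[C@H]5O[C@H]5CC4=O)C2
F7 | step 18 | tetracyclic γ-hydroxy enone (C11–OH; C12=C13; C14=O) | CO[C@H]1[C@H]2C[C@@H](C(C)C)[C@]3(CC[C@@]4(C)[C@H]([C@H]13)[C@@H](O)C=CC4=O)C2
F0 | step 23 | none | none
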